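## The problem

Euchrestaflavanone A (25) is a (2S)-flavanone. Ring C (O1, C2, C3, C4, C4a, C8a) is a chroman-4-one fused to a phloroglucinol-type ring A and carries ring B at C2. Ring A has free hydroxyls at C5 and C7 and a prenyl group at C8, between O1 and the C7 oxygen. Ring B has a 4'-hydroxyl with a second prenyl group beside it at C3'. The three ring A oxygens are equivalent in phloroglucinol, so the synthesis must decide which one becomes O1; the wrong choice leads to the 6-prenyl isomer. C2 is the only stereocentre, so no other centre can relay its configuration and it must come from a reagent or catalyst. It is also fragile: base opens ring C by retro-oxa-Michael reaction, and the para-oxygenated benzylic C2–O1 bond can ionise in acid. The two prenyl olefins exclude hydrogenolysis, ozonolysis, dihydroxylation, electrophilic halogen and hot protic acid, which closes them onto the neighbouring phenols. The enabling feature is the 1,3-relationship between the C4 carbonyl and the C2 oxygen. C4 is a ketone carbon between C4a of ring A and the C3 methylene, so its polarity can be inverted to an acyl anion, and C3 and C2 can then be supplied by an enantiopure aryl oxirane.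

## Retrosynthesis

**Unmasking last.** Target 25 is traced to its tris(methoxymethyl) ether 24, and 24 to dithioketal 23, in which C4 is still masked. No skeletal bond is cut; the point is the order. Keeping C4 as a dithiane until ring C is closed avoids a beta-hydroxy ketone that would dehydrate or undergo retro-aldol cleavage. Unveiling the ketone before the phenols means no free phenol meets the alkylating conditions. One kind of protecting group on O5, O7 and O4' allows a single final deprotection. Acetals are preferred to silyl ethers because a silyl group ortho to the dithianyl carbanion would be prone to migrate from oxygen to carbon.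

**O1–C2.** Cutting O1–C2 of 23 gives phenol–carbinol 22. The neighbouring cuts of ring C are worse. Closing C4–C4a by acylation needs strong acid, which neither the prenyl groups nor the benzylic ether stereocentre tolerate. Closing O1–C2 by conjugate addition creates C2 without control. An intramolecular Mitsunobu etherification uses the C2 hydroxyl as leaving group and inverts C2, so a (2R)-carbinol is required. The forward reaction needs exactly one free ring A oxygen, the one beside the prenyl group. In 21 this oxygen carries a fluoride-labile 2-(trimethylsilyl)ethoxymethyl (SEM) group, orthogonal to the MOM ethers.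

**C3–C4 (key disconnection).** Cutting C3–C4 of 21 gives the ring A dithiane 10, used as its lithio derivative 20, and the (S)-aryl oxirane 19. The cut falls between the two aromatic halves, so the route is convergent. The alternative C2–C3 aldol cut would require absolute control in a methyl ketone aldol and would give the free beta-hydroxy ketone that the plan wants to avoid. Both fragments are simple monocyclic arenes. The forward reaction must attack the unsubstituted oxirane carbon only and leave the benzylic C–O bond intact. The carbinol then keeps the spatial arrangement of 19; the descriptor changes from S to R only because the CIP priorities change.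

**Ring B fragment.** Oxirane 19 is traced through chlorohydrin 18 to alpha-chloro ketone 17. The ketone comes from aryllithium 16 and chloroacetamide 15, the aryllithium from bromide 14, and 14 from 4-bromophenol (11) and prenyl bromide (12) via phenol 13. Asymmetric reduction of a chloro ketone is preferred to asymmetric epoxidation or dihydroxylation of a styrene, because those oxidants would also attack the trisubstituted prenyl olefin. The para-bromine blocks the para position during C-prenylation and then serves as the handle for metalation.

**Ring A fragment.** Dithiane 10 is the SEM ether of phenol 9, the thioacetal of salicylaldehyde 7 with dithiol 8. The SEM group is added after thioacetalisation so that one fewer acetal faces the Lewis acid. Aldehyde 7 comes from phenol 6 by ortho-formylation, which forms the C4–C4a bond at the only free ortho carbon. Phenol 6 is traced through allyl ether 5 and propargyl ether 4 to bis-MOM phenol 2 and chloride 3, and 2 to phloroglucinol (1). The Claisen rearrangement of 5 is preferred to direct C-prenylation of 2, which could also alkylate the para carbon and feed the 6-prenyl series. The rearrangement places the prenyl group on the carbon next to the oxygen that carried it. Formylation then occupies the other side of the same oxygen, so this oxygen, flanked by C8 and C4a, is unambiguously O1.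

## Roads not taken

**Alternative 1:** Ring A is cut at C4a–C5 and C8–C8a. A prenyl-bearing bis-silyl dienol ether A3 would add across the C4a=C8a bond of the (2S)-2-aryl-5-sulfinyl-dihydropyranone A2, and loss of sulfenic acid and methanol would aromatise the adduct to the 4'-MOM ether A1.
- Merits: the 8-prenyl regiochemistry is written into the diene, no phloroglucinol oxygen needs to be differentiated, and A1 is one deprotection from the target. In ring A economy this road is better than the chosen plan, which spends seven steps on dithiane 10.
- Weak points: A2 is a vinylogous ester and an electron-rich, poor dienophile. The reacting diene terminus carries the prenyl chain and is hindered. The cycloaddition must form a fully substituted C4a centre. A2 holds the C2 stereocentre beta to the enone through the ring oxygen, where heat or Lewis acid can open the ring. A2 also needs its own enantioselective synthesis.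
- Comparison: the cycloaddition has no close precedent on this substrate class. The chosen plan sets against the shorter ring A construction the fact that every one of its steps is an established reaction type.

**Alternative 2:** O1–C2 is cut with creation of the stereocentre. The phenoxide of 6 would attack the aryl-substituted terminus of the allyl complex formed from cinnamyl carbonate A5, [Ir(cod)Cl]2 and a chiral phosphoramidite, giving the branched (S)-ether A4.
- Merits: C2 is set catalytically while O1 is joined, phenol 6 is used directly without the SEM detour, and no Mitsunobu step is needed. Up to A4 this road is shorter than the chosen one.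
- Weak points: the phenoxide is ortho-substituted and the allyl fragment is electron-rich, so the branched ether can re-ionise, lose enantiopurity and drift to the linear isomer. The vinyl group must then be converted to the C3–C4 acyl unit in the presence of two other olefins. Ring C must finally be closed at C4–C4a by electrophilic acylation, whose acidic activation threatens the MOM ethers, the prenyl groups and the doubly activated benzylic ether stereocentre.
- Comparison: the chosen plan has more protecting-group steps, but C4 already sits on ring A at the ketone oxidation level and the ring closes under neutral conditions.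

**Alternative 3:** No strategic bond is cut. The racemic tris-MOM flavanone A7 would be made by classical condensation and ring closure, then reduced with RuCl(p-cymene)(TsDPEN), a divalent ruthenium complex, in 2-propanol with KOH. Only the 2S ketone should be reduced while the 2R enantiomer racemises, giving the cis-flavan-4-ol A6, which is then reoxidised.
- Merits: A7 is available in the fewest steps of any plan, by robust chemistry and without cryogenic organometallics. On step count this road is better.
- Weak points: the resolution needs racemisation to outrun reduction of a 5-alkoxy, doubly ortho-substituted, electron-rich aryl ketone, which is a slow hydride acceptor. Under KOH the ring-opened enone is favoured when O5 is protected, and it can itself be reduced. The same differentiation of ring A oxygens is still needed. A reduction–reoxidation pair is added.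
- Comparison: the chosen plan sets the stereocentre on a simple alpha-chloro aryl ketone, a well-behaved substrate for transfer hydrogenation, and transfers it by two stereospecific substitutions.

Key step: step 12

Remark: salts formed by simple deprotonation of O–H groups are not numbered; organolithium species carried on in the same flask are. The sense of the transfer hydrogenation in step 11 is assigned by analogy with aryl methyl ketones.

## Route

Step 1
Reactants: 1 phloroglucinol (benzene-1,3,5-triol)
Product: 2 3,5-bis(methoxymethoxy)phenol
Conditions: MOMCl (2.0 equiv), i-Pr2NEt, THF, 0 °C to rt; chromatographic separation from mono- and tris-ether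
Reagents that add atoms: chloromethyl methyl ether (MOMCl), COCCl
Why: O-alkylation of a phenol with an alpha-chloro ether; the three hydroxyls are equivalent, so two equivalents should give the bis-ether as the main component of a statistical mixture, from which under- and over-alkylated material is separated.

Step 2
Reactants: 2 3,5-bis(methoxymethoxy)phenol; 3 3-chloro-3-methylbut-1-yne
Product: 4 1,3-bis(methoxymethoxy)-5-[(2-methylbut-3-yn-2-yl)oxy]benzene
Conditions: DBU, CuCl2·2H2O (cat.), MeCN, 0 °C
Reagents that add atoms: none
Why: Copper-catalysed O-alkylation of phenols with tertiary propargylic chlorides is the standard entry to aryl 1,1-dimethylpropargyl ethers, and the unhindered phenol 2 is a favourable substrate.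

Step 3
Reactants: 4 1,3-bis(methoxymethoxy)-5-[(2-methylbut-3-yn-2-yl)oxy]benzene
Product: 5 1,3-bis(methoxymethoxy)-5-[(2-methylbut-3-en-2-yl)oxy]benzene
Conditions: H2 (1 atm), Lindlar catalyst (Pd on CaCO3 poisoned with Pb(OAc)2), quinoline, EtOAc, rt
Reagents that add atoms: none
Why: Lindlar semihydrogenation of a terminal alkyne should stop at the alkene; no other reducible group is present at this stage.

Step 4
Reactants: 5 1,3-bis(methoxymethoxy)-5-[(2-methylbut-3-en-2-yl)oxy]benzene
Product: 6 3,5-bis(methoxymethoxy)-2-(3-methylbut-2-en-1-yl)phenol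
Conditions: PhMe, 110 °C
Reagents that add atoms: none
Why: Aromatic Claisen rearrangement of a 1,1-dimethylallyl aryl ether transposes the allyl unit to the ortho carbon as a linear prenyl group; the two ortho positions are equivalent and carry hydrogen, so the dienone tautomerises and no para migration is expected.

Step 5
Reactants: 6 3,5-bis(methoxymethoxy)-2-(3-methylbut-2-en-1-yl)phenol
Product: 7 2-hydroxy-4,6-bis(methoxymethoxy)-3-(3-methylbut-2-en-1-yl)benzaldehyde
Conditions: MgCl2, Et3N, (CH2O)n, MeCN, 80 °C
Reagents that add atoms: paraformaldehyde (reacts as formaldehyde), C=O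
Why: Magnesium-mediated ortho-formylation of phenols (Casnati–Skattebøl): the magnesium phenoxide delivers formaldehyde to the ortho carbon and a second formaldehyde oxidises the hydroxymethyl intermediate; the only free ortho position is used, so the para carbon between the two acetal oxygens should stay untouched.

Step 6
Reactants: 7 2-hydroxy-4,6-bis(methoxymethoxy)-3-(3-methylbut-2-en-1-yl)benzaldehyde; 8 propane-1,3-dithiol
Product: 9 2-(1,3-dithian-2-yl)-3,5-bis(methoxymethoxy)-6-(3-methylbut-2-en-1-yl)phenol
Conditions: Zn(OTf)2 (cat.), CH2Cl2, 0 °C to rt; Et3N quench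
Reagents that add atoms: none
Why: Lewis-acid-catalysed dithioacetalisation of an aldehyde; the trioxygenated ring stabilises the intermediate thionium ion, so a mild zinc triflate catalyst should suffice and spare the MOM ethers and the prenyl group.

Step 7
Reactants: 9 2-(1,3-dithian-2-yl)-3,5-bis(methoxymethoxy)-6-(3-methylbut-2-en-1-yl)phenol
Product: 10 2-[4,6-bis(methoxymethoxy)-3-(3-methylbut-2-en-1-yl)-2-{[2-(trimethylsilyl)ethoxy]methoxy}phenyl]-1,3-dithiane
Conditions: NaH, DMF, 0 °C; SEMCl, 0 °C to rt
Reagents that add atoms: 2-(trimethylsilyl)ethoxymethyl chloride (SEMCl), C[Si](C)(C)CCOCCl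
Why: Williamson-type alkylation of a sodium phenoxide with an alpha-chloro ether; the phenol is no longer hydrogen-bonded to a carbonyl, and NaH does not deprotonate the dithiane C–H.

Step 8
Reactants: 11 4-bromophenol; 12 1-bromo-3-methylbut-2-ene (prenyl bromide)
Product: 13 4-bromo-2-(3-methylbut-2-en-1-yl)phenol
Conditions: NaH, PhMe, 0 °C; then 12, rt
Reagents that add atoms: none
Why: ortho-C-alkylation of a sodium phenoxide in a non-polar solvent, where the tight ion pair directs the allylic halide to the ortho carbon; the para position is blocked by bromine and the O-prenyl ether by-product is separable.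

Step 9
Reactants: 13 4-bromo-2-(3-methylbut-2-en-1-yl)phenol
Product: 14 4-bromo-1-(methoxymethoxy)-2-(3-methylbut-2-en-1-yl)benzene
Conditions: MOMCl, i-Pr2NEt, CH2Cl2, 0 °C to rt
Reagents that add atoms: chloromethyl methyl ether (MOMCl), COCCl
Why: Standard MOM protection of a phenol; the acetal survives the organolithium and basic steps that follow.

Step 10
Reactants: 14 4-bromo-1-(methoxymethoxy)-2-(3-methylbut-2-en-1-yl)benzene; 15 2-chloro-N-methoxy-N-methylacetamide
Product: 17 2-chloro-1-[4-(methoxymethoxy)-3-(3-methylbut-2-en-1-yl)phenyl]ethan-1-one, via aryllithium 16 (not isolated)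
Conditions: n-BuLi, THF, −78 °C; then 15, −78 °C; aq NH4Cl
Reagents that add atoms: n-butyllithium, [Li]CCCC (supplies only the lithium of 16)
Why: Bromine–lithium exchange followed by Weinreb ketone synthesis; the chelated tetrahedral intermediate prevents over-addition and the chloroacetamide is an established reagent for alpha-chloro ketones.

Step 11
Reactants: 17 2-chloro-1-[4-(methoxymethoxy)-3-(3-methylbut-2-en-1-yl)phenyl]ethan-1-one
Product: 19 (2S)-2-[4-(methoxymethoxy)-3-(3-methylbut-2-en-1-yl)phenyl]oxirane, via (S)-chlorohydrin 18 (not isolated)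
Conditions: Cp*RhCl[(R,R)-TsDPEN] (cat.), HCO2H–Et3N (5:2), EtOAc, rt; then 2 M aq NaOH, 0 °C to rt
Reagents that add atoms: none
Why: Noyori-type asymmetric transfer hydrogenation of an alpha-chloro aryl ketone; the (R,R) ligand delivers hydride to the face that gives (R)-1-arylethanols from aryl methyl ketones, which is the (S)-chlorohydrin here because CH2Cl outranks aryl. Base then closes the oxirane by intramolecular SN2 at CH2 without touching the stereocentre, and isolated trisubstituted olefins are inert to transfer hydrogenation.

Step 12
Reactants: 10 2-[4,6-bis(methoxymethoxy)-3-(3-methylbut-2-en-1-yl)-2-{[2-(trimethylsilyl)ethoxy]methoxy}phenyl]-1,3-dithiane; 19 (2S)-2-[4-(methoxymethoxy)-3-(3-methylbut-2-en-1-yl)phenyl]oxirane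
Product: 21 (1R)-2-{2-[4,6-bis(methoxymethoxy)-3-(3-methylbut-2-en-1-yl)-2-{[2-(trimethylsilyl)ethoxy]methoxy}phenyl]-1,3-dithian-2-yl}-1-[4-(methoxymethoxy)-3-(3-methylbut-2-en-1-yl)phenyl]ethan-1-ol, via 2-lithio-1,3-dithiane 20 (not isolated)
Conditions: 10 (1.3 equiv), n-BuLi, THF, −78 to −20 °C; then DMPU, 19, −78 to 0 °C; aq NH4Cl
Reagents that add atoms: n-butyllithium, [Li]CCCC (supplies only the lithium of 20)
Why: n-BuLi removes the dithiane C–H to give the sulfur-stabilised carbanion 20 at the future C4, which opens oxirane 19 by SN2 attack at the unsubstituted carbon and forms the C3–C4 bond. The closest known reaction type is the Corey–Seebach alkylation of 2-aryl-2-lithio-1,3-dithianes with monosubstituted epoxides. No ring closes and no stereocentre is created: the benzylic C–O bond is not broken, so the carbinol keeps the spatial arrangement of 19 and is R only by CIP priority. Two selectivities are needed. The first is the site of metalation: the dithiane C–H is several pK units more acidic than the ring C–H between the two MOM-oxy groups, the flanking acetal oxygens hold lithium next to it, and warming to −20 °C lets any aryllithium equilibrate to 20. The second is terminal rather than benzylic opening: the tertiary carbanion is bulky, no Lewis acid is present, and DMPU sequesters lithium so the electron-rich benzylic carbon is not activated toward ionisation or rearrangement. All acetals, both olefins and the SEM group are inert to the base.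

Step 13
Reactants: 21 (1R)-2-{2-[4,6-bis(methoxymethoxy)-3-(3-methylbut-2-en-1-yl)-2-{[2-(trimethylsilyl)ethoxy]methoxy}phenyl]-1,3-dithian-2-yl}-1-[4-(methoxymethoxy)-3-(3-methylbut-2-en-1-yl)phenyl]ethan-1-ol
Product: 22 2-{2-[(2R)-2-hydroxy-2-[4-(methoxymethoxy)-3-(3-methylbut-2-en-1-yl)phenyl]ethyl]-1,3-dithian-2-yl}-3,5-bis(methoxymethoxy)-6-(3-methylbut-2-en-1-yl)phenol
Conditions: TBAF, THF–DMPU, 65 °C
Reagents that add atoms: none
Why: Fluoride-induced fragmentation of an aryl SEM ether (attack at silicon, loss of ethene and formaldehyde, phenoxide as leaving group); MOM ethers, the dithiane, the carbinol and the olefins do not react with fluoride.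

Step 14
Reactants: 22 2-{2-[(2R)-2-hydroxy-2-[4-(methoxymethoxy)-3-(3-methylbut-2-en-1-yl)phenyl]ethyl]-1,3-dithian-2-yl}-3,5-bis(methoxymethoxy)-6-(3-methylbut-2-en-1-yl)phenol
Product: 23 (2S)-5,7-bis(methoxymethoxy)-2-[4-(methoxymethoxy)-3-(3-methylbut-2-en-1-yl)phenyl]-8-(3-methylbut-2-en-1-yl)-2,3-dihydrospiro[chromene-4,2'-[1,3]dithiane]
Conditions: PPh3, DIAD, THF, 0 °C to rt
Reagents that add atoms: none
Why: Intramolecular Mitsunobu etherification (6-exo-tet): the phenol displaces the activated benzylic oxygen with inversion, converting the (R)-carbinol into the (2S)-chroman. The quaternary dithiane carbon favours closure, and with C4 masked no dehydration toward an enone is possible.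

Step 15
Reactants: 23 (2S)-5,7-bis(methoxymethoxy)-2-[4-(methoxymethoxy)-3-(3-methylbut-2-en-1-yl)phenyl]-8-(3-methylbut-2-en-1-yl)-2,3-dihydrospiro[chromene-4,2'-[1,3]dithiane]
Product: 24 (2S)-5,7-bis(methoxymethoxy)-2-[4-(methoxymethoxy)-3-(3-methylbut-2-en-1-yl)phenyl]-8-(3-methylbut-2-en-1-yl)-2,3-dihydro-4H-chromen-4-one
Conditions: MeI, CaCO3, MeCN–H2O (9:1), 45 °C
Reagents that add atoms: water, O
Why: Alkylative hydrolysis of a dithiane: S-methylation and ring opening are assisted by the electron-rich aryl group, and the buffered, non-oxidising conditions leave olefins, acetals and the C2 stereocentre alone; no free phenol is present to be methylated.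

Step 16
Reactants: 24 (2S)-5,7-bis(methoxymethoxy)-2-[4-(methoxymethoxy)-3-(3-methylbut-2-en-1-yl)phenyl]-8-(3-methylbut-2-en-1-yl)-2,3-dihydro-4H-chromen-4-one
Product: 25 euchrestaflavanone A, (2S)-5,7-dihydroxy-2-[4-hydroxy-3-(3-methylbut-2-en-1-yl)phenyl]-8-(3-methylbut-2-en-1-yl)-2,3-dihydro-4H-chromen-4-one
Conditions: 3 M HCl, MeOH, rt to 40 °C, stopped at full conversion
Reagents that add atoms: none
Why: Acid-catalysed acetal exchange of aryl MOM ethers with methanol, the usual final step for prenylated flavanones; kept cool and short so that the prenyl groups and C2 are not affected.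

## Compound list

1 | phloroglucinol | Oc1cc(O)cc(O)c1 | starting material
2 | 3,5-bis(methoxymethoxy)phenol | COCOc1cc(O)cc(OCOC)c1 | intermediate
3 | 3-chloro-3-methylbut-1-yne | C#CC(C)(C)Cl | starting material
4 | 1,3-bis(methoxymethoxy)-5-[(2-methylbut-3-yn-2-yl)oxy]benzene | C#CC(C)(C)Oc1cc(OCOC)cc(OCOC)c1 | intermediate
5 | 1,3-bis(methoxymethoxy)-5-[(2-methylbut-3-en-2-yl)oxy]benzene | C=CC(C)(C)Oc1cc(OCOC)cc(OCOC)c1 | intermediate
6 | 3,5-bis(methoxymethoxy)-2-(3-methylbut-2-en-1-yl)phenol | CC(C)=CCc1c(O)cc(OCOC)cc1OCOC | intermediate
7 | 2-hydroxy-4,6-bis(methoxymethoxy)-3-(3-methylbut-2-en-1-yl)benzaldehyde | CC(C)=CCc1c(O)c(C=O)c(OCOC)cc1OCOC | intermediate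
8 | propane-1,3-dithiol | SCCCS | starting material
9 | 2-(1,3-dithian-2-yl)-3,5-bis(methoxymethoxy)-6-(3-methylbut-2-en-1-yl)phenol | CC(C)=CCc1c(O)c(C2SCCCS2)c(OCOC)cc1OCOC | intermediate
10 | 2-[4,6-bis(methoxymethoxy)-3-(3-methylbut-2-en-1-yl)-2-{[2-(trimethylsilyl)ethoxy]methoxy}phenyl]-1,3-dithiane | CC(C)=CCc1c(OCOCC[Si](C)(C)C)c(C2SCCCS2)c(OCOC)cc1OCOC | intermediate
11 | 4-bromophenol | Oc1ccc(Br)cc1 | starting material
12 | 1-bromo-3-methylbut-2-ene (prenyl bromide) | CC(C)=CCBr | starting material
13 | 4-bromo-2-(3-methylbut-2-en-1-yl)phenol | CC(C)=CCc1cc(Br)ccc1O | intermediate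
14 | 4-bromo-1-(methoxymethoxy)-2-(3-methylbut-2-en-1-yl)benzene | CC(C)=CCc1cc(Br)ccc1OCOC | intermediate
15 | 2-chloro-N-methoxy-N-methylacetamide | CON(C)C(=O)CCl | starting material
16 | [4-(methoxymethoxy)-3-(3-methylbut-2-en-1-yl)phenyl]lithium | [Li]c1ccc(OCOC)c(CC=C(C)C)c1 | intermediate
17 | 2-chloro-1-[4-(methoxymethoxy)-3-(3-methylbut-2-en-1-yl)phenyl]ethan-1-one | CC(C)=CCc1cc(C(=O)CCl)ccc1OCOC | intermediate
18 | (1S)-2-chloro-1-[4-(methoxymethoxy)-3-(3-methylbut-2-en-1-yl)phenyl]ethan-1-ol | CC(C)=CCc1cc([C@H](O)CCl)ccc1OCOC | intermediate
19 | (2S)-2-[4-(methoxymethoxy)-3-(3-methylbut-2-en-1-yl)phenyl]oxirane | CC(C)=CCc1cc([C@H]2CO2)ccc1OCOC | intermediate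
20 | {2-[4,6-bis(methoxymethoxy)-3-(3-methylbut-2-en-1-yl)-2-{[2-(trimethylsilyl)ethoxy]methoxy}phenyl]-1,3-dithian-2-yl}lithium | [Li]C1(c2c(OCOCC[Si](C)(C)C)c(CC=C(C)C)c(OCOC)cc2OCOC)SCCCS1 | intermediate
21 | (1R)-2-{2-[4,6-bis(methoxymethoxy)-3-(3-methylbut-2-en-1-yl)-2-{[2-(trimethylsilyl)ethoxy]methoxy}phenyl]-1,3-dithian-2-yl}-1-[4-(methoxymethoxy)-3-(3-methylbut-2-en-1-yl)phenyl]ethan-1-ol | C[Si](C)(C)CCOCOc1c(CC=C(C)C)c(OCOC)cc(OCOC)c1C1(C[C@@H](O)c2ccc(OCOC)c(CC=C(C)C)c2)SCCCS1 | intermediate
22 | 2-{2-[(2R)-2-hydroxy-2-[4-(methoxymethoxy)-3-(3-methylbut-2-en-1-yl)phenyl]ethyl]-1,3-dithian-2-yl}-3,5-bis(methoxymethoxy)-6-(3-methylbut-2-en-1-yl)phenol | Oc1c(CC=C(C)C)c(OCOC)cc(OCOC)c1C1(C[C@@H](O)c2ccc(OCOC)c(CC=C(C)C)c2)SCCCS1 | intermediate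
23 | (2S)-5,7-bis(methoxymethoxy)-2-[4-(methoxymethoxy)-3-(3-methylbut-2-en-1-yl)phenyl]-8-(3-methylbut-2-en-1-yl)-2,3-dihydrospiro[chromene-4,2'-[1,3]dithiane] | CC(C)=CCc1cc([C@@H]2CC3(SCCCS3)c3c(OCOC)cc(OCOC)c(CC=C(C)C)c3O2)ccc1OCOC | intermediate
24 | (2S)-5,7-bis(methoxymethoxy)-2-[4-(methoxymethoxy)-3-(3-methylbut-2-en-1-yl)phenyl]-8-(3-methylbut-2-en-1-yl)-2,3-dihydro-4H-chromen-4-one | CC(C)=CCc1cc([C@@H]2CC(=O)c3c(OCOC)cc(OCOC)c(CC=C(C)C)c3O2)ccc1OCOC | intermediate
25 | euchrestaflavanone A, (2S)-5,7-dihydroxy-2-[4-hydroxy-3-(3-methylbut-2-en-1-yl)phenyl]-8-(3-methylbut-2-en-1-yl)-2,3-dihydro-4H-chromen-4-one | CC(C)=CCc1cc([C@@H]2CC(=O)c3c(O)cc(O)c(CC=C(C)C)c3O2)ccc1O | target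

## Step count and least certain steps

Total: 16 steps. Longest linear sequence: 12 steps (steps 1–7 and 12–16); the ring B branch contributes steps 8–11.

**Step 12 (key step).**
- What may go wrong: lithiation at the ring C–H between the two MOM-oxy groups instead of the dithiane carbon; slow opening, because the carbanion sits between two ortho substituents; attack at the benzylic carbon or lithium-induced rearrangement of the electron-rich oxirane.
- Fallback: run the coupling on the unprotected phenol. Phenol 9 is treated with two equivalents of n-BuLi to give the phenoxide–dithianyl dianion, a known way of using 2-(2-hydroxyaryl)-1,3-dithianes with epoxides. This removes the SEM group as a director of ring metalation and holds lithium at the phenoxide beside the carbanion. Addition of 19 then gives 22 directly. The fallback sets out from 9, returns at 22, and omits steps 7 and 13.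

**Step 6 (thioacetalisation).**
- What may go wrong: loss of a MOM group by acetal exchange with the dithiol, or acid-induced closure of the prenyl chain onto the free phenol.
- Fallback: avoid both the aldehyde and the acid by Gassman-type ortho-dithianylation. 1,3-Dithiane is chlorinated with N-chlorosuccinimide at low temperature, phenol 6 is added, and Et3N triggers the [2,3]-sigmatropic shift of the aryloxysulfonium ylide to the ortho carbon. The fallback sets out from 6, returns at 9, and omits step 5.

**Step 13 (SEM removal).**
- What may go wrong: sluggish cleavage of the hindered aryl SEM ether, so that forcing fluoride conditions are needed.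
- Fallback: replace SEM by allyl. Phenol 9 is allylated (allyl bromide, K2CO3) to 2-[2-(allyloxy)-4,6-bis(methoxymethoxy)-3-(3-methylbut-2-en-1-yl)phenyl]-1,3-dithiane F1. Lithiation and opening of 19 as in step 12 give the allyl ether carbinol F2. Deallylation with Pd(PPh3)4 (zerovalent palladium) and morpholine gives 22. The fallback sets out from 9 and returns at 22.

**Step 14 (Mitsunobu closure).**
- What may go wrong: ionisation of the para-oxygenated benzylic oxyphosphonium ion, with partial loss of configuration, or elimination to the styrene.
- Fallback: give up the stereospecific closure and let a catalyst set C2. Alkylative hydrolysis of the dithiane of 22 gives the beta-hydroxy ketone F3. Dehydration gives the (E)-2'-hydroxychalcone F4. Enantioselective intramolecular oxa-Michael addition with a bifunctional cinchona–thiourea catalyst gives 24. The fallback sets out from 22 and returns at 24; its selectivity on this substitution pattern would have to be established.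

**Step 16 (MOM removal).**
- What may go wrong: acid-promoted closure of a prenyl group onto its neighbouring phenol, addition of methanol to the olefins, or erosion of C2 through reversible opening at the para-hydroxybenzylic position.
- Fallback: avoid protic acid. Treatment of 24 with TESOTf and 2,2'-bipyridyl exchanges the aryl MOM ethers for silyl ethers, giving the tris(triethylsilyl) ether F5. Buffered fluoride (TBAF–AcOH, 0 °C) then releases 25. The fallback sets out from 24 and returns at 25.

## Further compounds

F0 | step 12 | none | none
F0 | step 6 | none | none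
F1 | step 13 | 2-[2-(allyloxy)-4,6-bis(methoxymethoxy)-3-(3-methylbut-2-en-1-yl)phenyl]-1,3-dithiane | C=CCOc1c(CC=C(C)C)c(OCOC)cc(OCOC)c1C1SCCCS1
F2 | step 13 | (1R)-2-{2-[2-(allyloxy)-4,6-bis(methoxymethoxy)-3-(3-methylbut-2-en-1-yl)phenyl]-1,3-dithian-2-yl}-1-[4-(methoxymethoxy)-3-(3-methylbut-2-en-1-yl)phenyl]ethan-1-ol | C=CCOc1c(CC=C(C)C)c(OCOC)cc(OCOC)c1C1(C[C@@H](O)c2ccc(OCOC)c(CC=C(C)C)c2)SCCCS1
F3 | step 14 | (3R)-3-hydroxy-1-[2-hydroxy-4,6-bis(methoxymethoxy)-3-(3-methylbut-2-en-1-yl)phenyl]-3-[4-(methoxymethoxy)-3-(3-methylbut-2-en-1-yl)phenyl]propan-1-one | Oc1c(CC=C(C)C)c(OCOC)cc(OCOC)c1C(=O)C[C@@H](O)c1ccc(OCOC)c(CC=C(C)C)c1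
F4 | step 14 | (E)-1-[2-hydroxy-4,6-bis(methoxymethoxy)-3-(3-methylbut-2-en-1-yl)phenyl]-3-[4-(methoxymethoxy)-3-(3-methylbut-2-en-1-yl)phenyl]prop-2-en-1-one | Oc1c(CC=C(C)C)c(OCOC)cc(OCOC)c1C(=O)/C=C/c1ccc(OCOC)c(CC=C(C)C)c1
F5 | step 16 | (2S)-5,7-bis(triethylsilyloxy)-2-[4-(triethylsilyloxy)-3-(3-methylbut-2-en-1-yl)phenyl]-8-(3-methylbut-2-en-1-yl)-2,3-dihydro-4H-chromen-4-one | CC(C)=CCc1cc([C@@H]2CC(=O)c3c(O[Si](CC)(CC)CC)cc(O[Si](CC)(CC)CC)c(CC=C(C)C)c3O2)ccc1O[Si](CC)(CC)CC
A1 | alternative 1 | (2S)-4'-O-(methoxymethyl)euchrestaflavanone A | CC(C)=CCc1cc([C@@H]2CC(=O)c3c(O)cc(O)c(CC=C(C)C)c3O2)ccc1OCOC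
A2 | alternative 1 | (2S)-2-[4-(methoxymethoxy)-3-(3-methylbut-2-en-1-yl)phenyl]-5-(phenylsulfinyl)-2,3-dihydro-4H-pyran-4-one | CC(C)=CCc1cc([C@@H]2CC(=O)C(S(=O)c3ccccc3)=CO2)ccc1OCOC
A3 | alternative 1 | 1-methoxy-7-methyl-1,3-bis(trimethylsilyloxy)octa-1,3,6-triene | COC(O[Si](C)(C)C)=CC(O[Si](C)(C)C)=CCC=C(C)C
A4 | alternative 2 | (S)-branched aryl allyl ether: 1,5-bis(methoxymethoxy)-3-({(1S)-1-[4-(methoxymethoxy)-3-(3-methylbut-2-en-1-yl)phenyl]prop-2-en-1-yl}oxy)-2-(3-methylbut-2-en-1-yl)benzene | CC(C)=CCc1cc([C@@H](Oc2cc(OCOC)cc(OCOC)c2CC=C(C)C)C=C)ccc1OCOC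
A5 | alternative 2 | methyl (E)-3-[4-(methoxymethoxy)-3-(3-methylbut-2-en-1-yl)phenyl]prop-2-en-1-yl carbonate | COC(=O)OC/C=C/c1ccc(OCOC)c(CC=C(C)C)c1
A6 | alternative 3 | (2S,4S)-5,7-bis(methoxymethoxy)-2-[4-(methoxymethoxy)-3-(3-methylbut-2-en-1-yl)phenyl]-8-(3-methylbut-2-en-1-yl)chroman-4-ol | CC(C)=CCc1cc([C@@H]2C[C@H](O)c3c(OCOC)cc(OCOC)c(CC=C(C)C)c3O2)ccc1OCOC
A7 | alternative 3 | racemic 5,7-bis(methoxymethoxy)-2-[4-(methoxymethoxy)-3-(3-methylbut-2-en-1-yl)phenyl]-8-(3-methylbut-2-en-1-yl)-2,3-dihydro-4H-chromen-4-one | CC(C)=CCc1cc(C2CC(=O)c3c(OCOC)cc(OCOC)c(CC=C(C)C)c3O2)ccc1OCOC
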